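## Retrosynthetic overview

1. The catechol is made last: target 22 comes from 6-chromenol 20 by ortho-oxygenation at C5 (ortho-quinone, then reduction).
2. The pyran ring is the last ring formed. Its C2–O1 bond, and with it the 2S centre, comes from hydroquinone allylic alcohol 18 by an enantioselective Brønsted-acid cyclodehydration.
3. 18 comes from a Heck coupling of bought 5-iodovanillin (15) with dienol 14, followed by Dakin oxidation.
4. 14 comes from trans-dimethyl octalone 8 by MeLi addition, ozonolysis and double methylenation. The enone ring is a temporary ring used only to fix the trans relationship of the two ring methyls.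
5. 8 comes from 2,6-dimethylcyclohexanone and methyl vinyl ketone by a chiral-imine Michael addition and aldol condensation. Ring order: cyclohexane (bought), temporary cyclohexenone (formed, then opened), pyran (last).

Assumption 1: the target is taken exactly as the SMILES gives it, i.e. (2S)-chromene carbon and a (1R,3R)-1,3-dimethyl-2-methylidenecyclohexyl group with the two ring methyls trans.
Assumption 2: the sense of induction of the step 9 catalyst is assigned in a pilot run; the R acid is written, and its mirror image is used if it gives the 2R epimer.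

## Route

Step 1
Reactants: 1 2,6-dimethylcyclohexan-1-one; 2 (S)-1-phenylethylamine
Product: 3 (S)-N-(2,6-dimethylcyclohexylidene)-1-phenylethanamine
Conditions: TsOH (cat.), toluene, reflux, Dean–Stark
Reagents that add atoms: none
Why: Acid-catalysed ketone–amine condensation with azeotropic removal of water gives the imine; no stereocentre of the target is fixed here because both α-carbons stay epimerisable.

Step 2
Reactants: 3 (S)-N-(2,6-dimethylcyclohexylidene)-1-phenylethanamine; 4 methyl vinyl ketone
Product: 6 (2R)-2,6-dimethyl-2-(3-oxobutyl)cyclohexan-1-one (C6 epimers), via Michael adduct imine 5 (not isolated)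
Conditions: 4 (1.5 equiv), THF, 40 °C, 3 d; then 20% aq AcOH, rt
Reagents that add atoms: water, O
Why: Chiral-imine Michael addition (aza-ene-type transfer through the secondary enamine tautomer): the enone is attacked by the substituted enamine carbon on the face anti to the phenyl group of the (S)-auxiliary, which sets the quaternary carbon as R, and aqueous acid then hydrolyses the imine; the C6 epimer ratio does not matter because step 3 equilibrates it.

Step 3
Reactants: 6 (2R)-2,6-dimethyl-2-(3-oxobutyl)cyclohexan-1-one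
Product: 8 (4aR,8R)-4a,8-dimethyl-4,4a,5,6,7,8-hexahydronaphthalen-2(3H)-one, via aldol ketol 7 (not isolated)
Conditions: NaOMe, MeOH, 65 °C, 12 h
Reagents that add atoms: none
Why: Intramolecular aldol condensation (ring-closing half of a Robinson annulation) gives the conjugated octalone, and NaOMe equilibrates the γ-carbon C8 through the dienolate to the isomer with the equatorial methyl trans to the angular methyl (the same preference that turns 6β-methyl into 6α-methyl 4-en-3-one steroids), which sets the secondary methyl centre as R; any residual cis isomer is removed by chromatography.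

Step 4
Reactants: 8 (4aR,8R)-4a,8-dimethyl-4,4a,5,6,7,8-hexahydronaphthalen-2(3H)-one
Product: 10 trimethyl{[(4aR,8R)-2,4a,8-trimethyl-2,3,4,4a,5,6,7,8-octahydronaphthalen-2-yl]oxy}silane (C2 epimers), via lithium alkoxide 9 (not isolated)
Conditions: MeLi, Et2O, −78 °C; then Me3SiCl, −78 °C → rt
Reagents that add atoms: methyllithium, [Li]C; chlorotrimethylsilane, C[Si](C)(C)Cl
Why: 1,2-Addition of methyllithium to the enone carbonyl followed by O-silylation of the tertiary alkoxide in the same flask; the new carbinol centre is deliberately taken as both epimers because it is flattened to a cation in step 9.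

Step 5
Reactants: 10 trimethyl{[(4aR,8R)-2,4a,8-trimethyl-2,3,4,4a,5,6,7,8-octahydronaphthalen-2-yl]oxy}silane
Product: 12 4-[(1R,3R)-1,3-dimethyl-2-oxocyclohexyl]-2-methyl-2-(trimethylsilyloxy)butanal, via ozonide 11 (not isolated)
Conditions: O3, CH2Cl2, −78 °C; then Me2S, −78 °C → rt
Reagents that add atoms: ozone, [O-][O+]=O
Why: Ozonolysis of the only C=C bond with reductive work-up opens the temporary ring to the ring ketone and the α-silyloxy aldehyde; the neutral conditions leave the epimerisable CH(CH3) centre next to the new ketone untouched.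

Step 6
Reactants: 12 4-[(1R,3R)-1,3-dimethyl-2-oxocyclohexyl]-2-methyl-2-(trimethylsilyloxy)butanal
Product: 14 3-methyl-5-[(1R,3R)-1,3-dimethyl-2-methylidenecyclohexyl]pent-1-en-3-ol (C3 epimers), via dienol silyl ether 13 (not isolated)
Conditions: Cp2Ti(μ-CH2)(μ-Cl)AlMe2 (Tebbe reagent, 3 equiv), pyridine, THF–toluene, −40 °C → rt; then K2CO3 (cat.), MeOH, rt
Reagents that add atoms: Tebbe reagent (written as Cp2Ti=CH2·ClAlMe2), C=[Ti](C1C=CC=C1)C1C=CC=C1.C[Al](C)Cl
Why: Tebbe methylenation converts both the aldehyde and the hindered ketone into C=CH2 through titanium oxetanes without basic enolisation, so the α-stereocentre is kept, and mild methanolysis then frees the tertiary alcohol.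

Step 7
Reactants: 14 3-methyl-5-[(1R,3R)-1,3-dimethyl-2-methylidenecyclohexyl]pent-1-en-3-ol; 15 5-iodovanillin
Product: 16 4-hydroxy-3-[(1E)-3-hydroxy-3-methyl-5-((1R,3R)-1,3-dimethyl-2-methylidenecyclohexyl)pent-1-en-1-yl]-5-methoxybenzaldehyde
Conditions: Pd(OAc)2 (5 mol %), NaHCO3, Bu4NCl, DMF, 50 °C, argon
Reagents that add atoms: none
Why: Mizoroki–Heck reaction under ligand-free phase-transfer conditions: the aryl–palladium species adds to the unhindered vinyl group at its terminal carbon and β-hydride elimination gives the E-styrene (the carbinol carbon has no hydrogen), while the hindered ring methylidene does not insert.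

Step 8
Reactants: 16 4-hydroxy-3-[(1E)-3-hydroxy-3-methyl-5-((1R,3R)-1,3-dimethyl-2-methylidenecyclohexyl)pent-1-en-1-yl]-5-methoxybenzaldehyde
Product: 18 2-[(1E)-3-hydroxy-3-methyl-5-((1R,3R)-1,3-dimethyl-2-methylidenecyclohexyl)pent-1-en-1-yl]-6-methoxybenzene-1,4-diol, via aryl formate 17 (not isolated)
Conditions: H2O2 (30% aq, 1.1 equiv), NaOH (2 equiv), THF–H2O, 0 °C, argon
Reagents that add atoms: hydrogen peroxide, OO
Why: Dakin oxidation: hydroperoxide adds to the aldehyde para to the phenoxide, aryl migration gives the formate and hydroxide cleaves it to the hydroquinone; the electron-rich, non-conjugated alkenes are inert to alkaline H2O2.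

Step 9
Reactants: 18 2-[(1E)-3-hydroxy-3-methyl-5-((1R,3R)-1,3-dimethyl-2-methylidenecyclohexyl)pent-1-en-1-yl]-6-methoxybenzene-1,4-diol
Product: 20 (2S)-2-{2-[(1R,3R)-1,3-dimethyl-2-methylidenecyclohexyl]ethyl}-8-methoxy-2-methyl-2H-chromen-6-ol, via ortho-quinone methide 19 (not isolated)
Conditions: (R)-3,3′-bis(2,4,6-triisopropylphenyl)-1,1′-binaphthyl-2,2′-diyl N-triflylphosphoramide (5 mol %), 5 Å MS, toluene (0.02 M), −60 °C, argon
Reagents that add atoms: none
Why: Proposed new method: the chiral acid ionises the tertiary alcohol (allylic and vinylogously benzylic to the ortho-hydroxyaryl ring), so both carbinol epimers converge on one allyl cation that is the O-protonated form of ortho-quinone methide 19; the phosphoramidate anion stays hydrogen-bonded to the phenolic OH as a contact ion pair, and the six-membered C–O closure (oxa-6π electrocyclisation of the bound quinone methide, formally a 6-endo allylic etherification) takes place on the face of the C(CH3)(CH2CH2R) terminus selected by the 3,3′-aryl pocket, giving the 2S centre under catalyst control while the remote ring stereocentres and the acid-sensitive methylidene are untouched at −60 °C; the closest known reaction type is the chiral N-triflylphosphoramide-catalysed intramolecular allylic substitution of 2-(3-aryl-3-hydroxyalkenyl)phenols to 2-aryl-2-alkyl-2H-chromenes, which has not been shown for a carbinol carrying two alkyl groups (methyl against a primary alkyl chain).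

Step 10
Reactants: 20 (2S)-2-{2-[(1R,3R)-1,3-dimethyl-2-methylidenecyclohexyl]ethyl}-8-methoxy-2-methyl-2H-chromen-6-ol
Product: 22 (2S)-2-{2-[(1R,3R)-1,3-dimethyl-2-methylidenecyclohexyl]ethyl}-8-methoxy-2-methyl-2H-chromene-5,6-diol, via ortho-quinone 21 (not isolated)
Conditions: IBX (1.05 equiv), DMF, 0 °C → rt, argon; then Na2S2O4, H2O–EtOAc, rt
Reagents that add atoms: 2-iodoxybenzoic acid (IBX), OI1(=O)OC(=O)c2ccccc12
Why: Regioselective ortho-oxygenation of the phenol with IBX (oxygen transfer from the aryloxy–iodine adduct to the ortho carbon para to the methoxy group, C5, which is also the most reactive position of 6-chromanols) gives the 5,6-quinone, and dithionite reduces it in the same flask to the catechol; no stereocentre is touched.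

## Compound list

1 | 2,6-dimethylcyclohexan-1-one (commercial cis/trans mixture) | CC1CCCC(C)C1=O | starting material
2 | (S)-1-phenylethylamine | C[C@H](N)c1ccccc1 | starting material
3 | (S)-N-(2,6-dimethylcyclohexylidene)-1-phenylethanamine | C[C@H](N=C1C(C)CCCC1C)c1ccccc1 | intermediate
4 | methyl vinyl ketone (but-3-en-2-one) | CC(=O)C=C | starting material
5 | 4-[(1R)-1,3-dimethyl-2-{[(1S)-1-phenylethyl]imino}cyclohexyl]butan-2-one (Michael adduct imine) | C[C@H](N=C1C(C)CCC[C@]1(C)CCC(C)=O)c1ccccc1 | intermediate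
6 | (2R)-2,6-dimethyl-2-(3-oxobutyl)cyclohexan-1-one (C6 epimers) | O=C1C(C)CCC[C@]1(C)CCC(C)=O | intermediate
7 | (4aR)-8a-hydroxy-4a,8-dimethyloctahydronaphthalen-2(1H)-one (aldol ketol) | O=C1CC2(O)C(C)CCC[C@]2(C)CC1 | intermediate
8 | (4aR,8R)-4a,8-dimethyl-4,4a,5,6,7,8-hexahydronaphthalen-2(3H)-one | O=C1C=C2[C@H](C)CCC[C@]2(C)CC1 | intermediate
9 | lithium (4aR,8R)-2,4a,8-trimethyl-2,3,4,4a,5,6,7,8-octahydronaphthalen-2-olate | [Li+].[O-]C1(C)C=C2[C@H](C)CCC[C@]2(C)CC1 | intermediate
10 | trimethyl{[(4aR,8R)-2,4a,8-trimethyl-2,3,4,4a,5,6,7,8-octahydronaphthalen-2-yl]oxy}silane (C2 epimers) | C[Si](C)(C)OC1(C)C=C2[C@H](C)CCC[C@]2(C)CC1 | intermediate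
11 | ozonide of 10 (1,2,4-trioxolane across the former C1=C8a bond) | C[Si](C)(C)OC1(C)CC[C@@]2(C)CCC[C@@H](C)C23OOC1O3 | intermediate
12 | 4-[(1R,3R)-1,3-dimethyl-2-oxocyclohexyl]-2-methyl-2-(trimethylsilyloxy)butanal | O=C1[C@H](C)CCC[C@]1(C)CCC(C)(O[Si](C)(C)C)C=O | intermediate
13 | trimethyl({3-methyl-5-[(1R,3R)-1,3-dimethyl-2-methylidenecyclohexyl]pent-1-en-3-yl}oxy)silane | C=C1[C@H](C)CCC[C@]1(C)CCC(C)(O[Si](C)(C)C)C=C | intermediate
14 | 3-methyl-5-[(1R,3R)-1,3-dimethyl-2-methylidenecyclohexyl]pent-1-en-3-ol (C3 epimers) | C=C1[C@H](C)CCC[C@]1(C)CCC(C)(O)C=C | intermediate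
15 | 5-iodovanillin (4-hydroxy-3-iodo-5-methoxybenzaldehyde) | COc1cc(C=O)cc(I)c1O | starting material
16 | 4-hydroxy-3-[(1E)-3-hydroxy-3-methyl-5-((1R,3R)-1,3-dimethyl-2-methylidenecyclohexyl)pent-1-en-1-yl]-5-methoxybenzaldehyde | C=C1[C@H](C)CCC[C@]1(C)CCC(C)(O)/C=C/c1cc(C=O)cc(OC)c1O | intermediate
17 | 4-hydroxy-3-[(1E)-3-hydroxy-3-methyl-5-((1R,3R)-1,3-dimethyl-2-methylidenecyclohexyl)pent-1-en-1-yl]-5-methoxyphenyl formate | C=C1[C@H](C)CCC[C@]1(C)CCC(C)(O)/C=C/c1cc(OC=O)cc(OC)c1O | intermediate
18 | 2-[(1E)-3-hydroxy-3-methyl-5-((1R,3R)-1,3-dimethyl-2-methylidenecyclohexyl)pent-1-en-1-yl]-6-methoxybenzene-1,4-diol | C=C1[C@H](C)CCC[C@]1(C)CCC(C)(O)/C=C/c1cc(O)cc(OC)c1O | intermediate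
19 | 4-hydroxy-2-methoxy-6-{3-methyl-5-[(1R,3R)-1,3-dimethyl-2-methylidenecyclohexyl]pent-2-en-1-ylidene}cyclohexa-2,4-dien-1-one (ortho-quinone methide, catalyst-bound) | C=C1[C@H](C)CCC[C@]1(C)CCC(C)=CC=C1C=C(O)C=C(OC)C1=O | intermediate
20 | (2S)-2-{2-[(1R,3R)-1,3-dimethyl-2-methylidenecyclohexyl]ethyl}-8-methoxy-2-methyl-2H-chromen-6-ol | C=C1[C@H](C)CCC[C@]1(C)CC[C@@]1(C)C=Cc2cc(O)cc(OC)c2O1 | intermediate
21 | (2S)-2-{2-[(1R,3R)-1,3-dimethyl-2-methylidenecyclohexyl]ethyl}-8-methoxy-2-methyl-2H-chromene-5,6-dione | C=C1[C@H](C)CCC[C@]1(C)CC[C@@]1(C)C=CC2=C(O1)C(OC)=CC(=O)C2=O | intermediate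
22 | (2S)-2-{2-[(1R,3R)-1,3-dimethyl-2-methylidenecyclohexyl]ethyl}-8-methoxy-2-methyl-2H-chromene-5,6-diol | C=C1[C@H](C)CCC[C@]1(C)CC[C@@]1(C)C=Cc2c(O)c(O)cc(OC)c2O1 | target

## Step count and risks

Total step count: 10. Longest linear sequence: 10 steps (1 to 22 through steps 1–10; 15 is bought and enters at step 7).

The three steps most likely to fail:

Step 9 (the new asymmetric ring closure; the catalyst must tell a methyl from a primary alkyl chain). Fallback, known chemistry: set out from 18 and cyclise with an achiral acid (pyridinium p-toluenesulfonate, CH2Cl2, rt), the ordinary acid-catalysed cyclodehydration of ortho-hydroxycinnamyl alcohols. This gives the 1:1 mixture of C2 epimers of the chromenol F1. The two diastereomers are then separated by preparative HPLC on a cellulose-carbamate chiral stationary phase, and the 2S epimer is 20, where the route is rejoined.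

Step 6 (double methylenation of a hindered, epimerisable ketone and an α-oxygenated aldehyde in one operation). Fallback: set out from 12 and replace the titanium carbene by a Peterson sequence. Me3SiCH2Li with CeCl3 (THF, −78 °C) adds to both carbonyls without enolisation to give the bis(β-hydroxysilane) F2. KH (THF, rt) then brings about the double syn-elimination to 13, where the route is rejoined before the methanolysis to 14.

Step 10 (ortho-oxygenation of an oxidation-prone chromenol; C5 against C7 selectivity and handling of the ortho-quinone). Fallback: set out from 20 and bring in the C5 oxygen through carbon. Magnesium-mediated ortho-formylation (MgCl2, Et3N, paraformaldehyde, MeCN, reflux) gives the salicylaldehyde F3. A Dakin oxidation (H2O2, NaOH, THF–H2O, 0 °C, argon) then passes through the aryl formate F4 and delivers 22 directly.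

## Further compounds

F1 | step 9 | 2-{2-[(1R,3R)-1,3-dimethyl-2-methylidenecyclohexyl]ethyl}-8-methoxy-2-methyl-2H-chromen-6-ol as the 1:1 mixture of C2 epimers | C=C1[C@H](C)CCC[C@]1(C)CCC1(C)C=Cc2cc(O)cc(OC)c2O1
F2 | step 6 | 5-[(1R,3R)-2-hydroxy-1,3-dimethyl-2-(trimethylsilylmethyl)cyclohexyl]-3-methyl-1-(trimethylsilyl)-3-(trimethylsilyloxy)pentan-2-ol | C[Si](C)(C)CC1(O)[C@H](C)CCC[C@]1(C)CCC(C)(O[Si](C)(C)C)C(O)C[Si](C)(C)C
F3 | step 10 | (2S)-2-{2-[(1R,3R)-1,3-dimethyl-2-methylidenecyclohexyl]ethyl}-6-hydroxy-8-methoxy-2-methyl-2H-chromene-5-carbaldehyde | C=C1[C@H](C)CCC[C@]1(C)CC[C@@]1(C)C=Cc2c(C=O)c(O)cc(OC)c2O1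
F4 | step 10 | (2S)-2-{2-[(1R,3R)-1,3-dimethyl-2-methylidenecyclohexyl]ethyl}-6-hydroxy-8-methoxy-2-methyl-2H-chromen-5-yl formate | C=C1[C@H](C)CCC[C@]1(C)CC[C@@]1(C)C=Cc2c(OC=O)c(O)cc(OC)c2O1
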